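**Fork odds.** The ratio I followed was the odds at a fork: a substrate molecule either meets reagent and becomes an adduct, or meets substrate and becomes homo dimer. As with two parallel drains, the split goes by the two rates. The first rate carries [reagent] and the second [substrate], so the odds run as [reagent]/[substrate].

| flask | substrate | reagent | remark | time |
|---|---|---|---|---|
| delta | 0.12 M | 0.252 M | run made earlier |  |
| zeta | 0.48 M | 0.252 M | run made earlier |  |
| beta | 0.24 M | 0.38 M | run made earlier |  |
| flask | 0.24 M | 0.252 M |  | 50 h |

| run | time / h | substrate / % | mono adduct / % | other mono adduct / % |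
|---|---|---|---|---|
| delta | 4.00 | 65.5 | 28.3 | 0 |
| delta | 6.00 | 53.9 | 36.9 | 0.8 |
| delta | 12.0 | 31.9 | 53.1 | 0.7 |
| delta | 20.0 | 19.3 | 64.2 | 2.2 |
| delta | 30.0 | 10.0 | 68.2 | 1.5 |
| delta | 48.0 | 3.1 | 69.6 | 1.0 |
| zeta | 4.00 | 57.6 | 20.7 | 0.6 |
| zeta | 6.00 | 47.1 | 25.9 | 1.1 |
| zeta | 12.0 | 31.6 | 34.3 | 0.1 |
| zeta | 20.0 | 23.2 | 38.2 | 1.7 |
| zeta | 30.0 | 15.8 | 39.8 | 1.0 |
| zeta | 48.0 | 11.6 | 41.5 | 1.2 |
| beta | 10.0 | 26.5 | 55.5 | 1.3 |
| beta | 20.0 | 11.2 | 64.8 | 0.8 |
| beta | 30.0 | 6.5 | 67.4 | 1.5 |
| beta | 40.0 | 3.2 | 66.3 | 1.4 |
| beta | 48.0 | 1.3 | 65.6 | 1.5 |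

(scatter of a reading: 0.5 percentage points)

- a species is counted by the substrate in it: one homo dimer counts as two
- candidate steps: substrate + reagent -> mono adduct; substrate + reagent -> other mono adduct; reagent + mono adduct -> double product; reagent + other mono adduct -> double product; 2 substrate -> homo dimer

- how much substrate there is at 50 h, in percent of the substrate charged
- how much mono adduct there is at 50 h, in percent of the substrate charged
- how much other mono adduct there is at 50 h, in percent of the substrate charged
- how much double product there is at 50 h, in percent of the substrate charged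

**Reading it.** In zeta at 4.00 h the adducts held 21.3%, and the gap in the balance, which I booked as homo dimer, held 21.1%. Dividing their ratio by the charge ratio gave the reading 1.92, the fork constant: odds per unit of [reagent]/[substrate], a selectivity factor.

**Flask against beta.** The flask differs from beta in reagent, 0.252 M against 0.38 M. I took the odds at the midpoint, when half the substrate had gone. Reagent spent by then, at the starting split, left [reagent] at 0.172 M in the flask and 0.290 M in beta. The midpoint odds were therefore 2.75 and 4.64. Because the flask's odds are lower, it ends apart from beta, not merely later: I expected a homo dimer share, one over one plus the odds, of 26.7% against 17.7% in beta.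

**The result.** The forecast said 7.6% substrate, 60.5% mono adduct, 1.2% other mono adduct and 9% double product, arguing that “Missing mass balance grows with substrate concentration, so the homo dimer clearly matters”. The flask gave 7.14%, 60.7%, 1.21% and 8.00%, with homo dimer at 22.9%, 3.8 percentage points under my share.

    substrate + reagent → mono adduct (k = 0.00620 /M/min)
    substrate + reagent → other mono adduct (k = 2.00 × 10⁻⁴ /M/min)
    reagent + mono adduct → double product (k = 4.80 × 10⁻⁴ /M/min)
    reagent + other mono adduct → double product (k = 0.00270 /M/min)
    2 substrate → homo dimer (k = 0.00150 /M/min)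

**Neighbour flask.** For the neighbour charged with 0.63 M of reagent, the same reckoning gave midpoint [reagent] of 0.530 M, odds of 8.49, higher than the flask's, and a homo dimer share of 10.5%. That neighbour held 9.06% homo dimer at 50 h, with 0.0488% substrate left. Its mono adduct stood at 54.3%, less than the flask's 60.7%, beside 36.4% double product.

All runs come from a simulation from invented constants.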